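**Retrosynthetic overview**

- The strategy rests on the 4-hydroxy-3-methylfuran-2(5H)-one ring (O1–C2–C3–C4–C5) and its exocyclic C5=C1′ double bond, in which ring oxygen O1 must lie trans to the (S)-methyl-bearing carbon C2′ (5E, the less stable geometry).
- The ring is closed last at C3–C4 by Dieckmann condensation of a methyl (2E)-2-(propanoyloxy)alk-2-enoate that already carries the full chain and the fixed geometry; it is the only ring formed, since the furan is bought.
- The enol ester C=C bond comes from a diaryl phosphonate Horner–Wadsworth–Emmons (HWE) olefination of the (S)-α-methyl aldehyde with methyl 2-(diphenoxyphosphoryl)-2-(propanoyloxy)acetate (from methyl glyoxylate, diphenyl phosphite and propanoyl chloride).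
- The aldehyde chain is joined at the 1,1-disubstituted alkene by B-alkyl Suzuki–Miyaura coupling of an (S)-2-methylpent-4-enyl silyl ether (Evans alkylation) with a 2-bromo-1-alkene furyl ketone.
- The bromodiene ketone comes from a Carroll rearrangement, which sets the (E)-trisubstituted alkene, of an isopropenyl carbinol (from 2,3-dibromopropene) with ethyl 3-(furan-3-yl)-3-oxopropanoate.

Key step: step 14

Remark: the tetronic acid is drawn as its 4-hydroxy enol tautomer; because the (5E)-ylidene is the less stable geometric isomer, the final compound is handled cold, in dim light and without strong acid or nucleophiles.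

**Route**

Step 1
Reactants: 1 tert-butyl acetate; 2 2,3-dibromopropene
Product: 4 tert-butyl 4-bromopent-4-enoate, via lithium enolate of tert-butyl acetate 3 (not isolated)
Conditions: LiN(iPr)2, THF, −78 °C; then 2, −78 → 0 °C
Reagents that add atoms: none
Why: The preformed lithium ester enolate displaces the allylic bromide of 2 (direct and allylic-transposed displacement give the same product) while the vinylic C–Br bond is inert, a standard ester enolate alkylation.

Step 2
Reactants: 4 tert-butyl 4-bromopent-4-enoate
Product: 5 4-bromopent-4-enal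
Conditions: iBu2AlH (1.1 equiv), CH2Cl2, −78 °C; MeOH, then aq. potassium sodium tartrate (KNaC4H4O6)
Reagents that add atoms: none
Why: Partial ester reduction with iBu2AlH at −78 °C stops at the tetrahedral aluminium hemiacetal, which releases the aldehyde only on work-up, and the vinyl bromide is not touched.

Step 3
Reactants: 5 4-bromopent-4-enal; 6 isopropenylmagnesium bromide
Product: 7 rac-6-bromo-2-methylhepta-1,6-dien-3-ol
Conditions: THF, −78 → 0 °C; aq. NH4Cl
Reagents that add atoms: none
Why: Grignard 1,2-addition of the alkenyl nucleophile to the unhindered aldehyde gives the isopropenyl carbinol; it is racemic, which is immaterial because this stereocentre is erased in step 4.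

Step 4
Reactants: 7 rac-6-bromo-2-methylhepta-1,6-dien-3-ol; 8 ethyl 3-(furan-3-yl)-3-oxopropanoate
Product: 11 (4E)-8-bromo-1-(furan-3-yl)-4-methylnona-4,8-dien-1-one, via allyl β-keto ester 9 (not isolated), via rearranged β-keto acid 10 (not isolated)
Conditions: DMAP (cat.), o-dichlorobenzene, 140 °C (−EtOH); then 175 °C (−CO2)
Reagents that add atoms: none
Why: Carroll rearrangement: DMAP-assisted transesterification gives allyl β-keto ester 9, whose ester enol undergoes a [3,3]-sigmatropic shift through a chair transition state with the CH2CH2C(Br)=CH2 chain equatorial, which sets the (4E)-trisubstituted alkene, and β-keto acid 10 loses CO2 at the reaction temperature.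

Step 5
Reactants: 12 (4R)-4-benzyl-3-propanoyl-1,3-oxazolidin-2-one; 13 allyl iodide
Product: 15 (4R)-4-benzyl-3-[(2S)-2-methylpent-4-enoyl]-1,3-oxazolidin-2-one, via sodium Z-enolate of the imide 14 (not isolated)
Conditions: NaN(SiMe3)2, THF, −78 °C; then 13, −78 → −40 °C
Reagents that add atoms: none
Why: Evans alkylation: the chelated sodium (Z)-enolate 14 is allylated on the face opposite the benzyl group of the (4R)-auxiliary, which sets the (S)-configured methyl stereocentre.

Step 6
Reactants: 15 (4R)-4-benzyl-3-[(2S)-2-methylpent-4-enoyl]-1,3-oxazolidin-2-one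
Product: 16 (2S)-2-methylpent-4-en-1-ol
Conditions: LiBH4, H2O (1 equiv), Et2O, 0 °C; aq. NaOH
Reagents that add atoms: none
Why: Reductive removal of the auxiliary: LiBH4 reduces the exocyclic imide carbonyl to the primary alcohol without touching the alkene or epimerising the adjacent stereocentre, and the oxazolidinone is recovered.

Step 7
Reactants: 16 (2S)-2-methylpent-4-en-1-ol
Product: 17 tert-butyldimethyl{[(2S)-2-methylpent-4-en-1-yl]oxy}silane
Conditions: TBSCl, imidazole, CH2Cl2, 0 °C → rt
Reagents that add atoms: tert-butyldimethylsilyl chloride (TBSCl), CC(C)(C)[Si](C)(C)Cl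
Why: Standard silylation of the primary alcohol masks it through the hydroboration and the basic cross-coupling.

Step 8
Reactants: 17 tert-butyldimethyl{[(2S)-2-methylpent-4-en-1-yl]oxy}silane; 11 (4E)-8-bromo-1-(furan-3-yl)-4-methylnona-4,8-dien-1-one
Product: 19 (4E,12S)-13-[(tert-butyldimethylsilyl)oxy]-1-(furan-3-yl)-4,12-dimethyl-8-methylidenetridec-4-en-1-one, via B-alkyl-9-BBN adduct 18 (not isolated)
Conditions: 9-BBN, THF, 0 °C → rt; then aq. Cs2CO3, 11, PdCl2(dppf) (5 mol%), AsPh3, DMF, rt
Reagents that add atoms: none
Why: Anti-Markovnikov hydroboration of the terminal alkene by 9-BBN gives primary alkylborane 18, whose B-alkyl Suzuki–Miyaura coupling with the 2-bromo-1-alkene of 11 (zerovalent palladium generated from PdCl2(dppf), base-activated transmetalation) forms the 1,1-disubstituted alkene; the ketone, furan and trisubstituted alkene of 11 never meet a B–H bond because the borane is made separately and the aqueous base is added first.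

Step 9
Reactants: 19 (4E,12S)-13-[(tert-butyldimethylsilyl)oxy]-1-(furan-3-yl)-4,12-dimethyl-8-methylidenetridec-4-en-1-one
Product: 20 (4E,12S)-1-(furan-3-yl)-13-hydroxy-4,12-dimethyl-8-methylidenetridec-4-en-1-one
Conditions: HF·pyridine, pyridine, THF, 0 °C → rt
Reagents that add atoms: none
Why: Fluoride-mediated Si–O cleavage (desilylation) in a pyridine-buffered medium leaves the ketone, the furan and both alkenes unchanged.

Step 10
Reactants: 20 (4E,12S)-1-(furan-3-yl)-13-hydroxy-4,12-dimethyl-8-methylidenetridec-4-en-1-one
Product: 21 (2S,9E)-13-(furan-3-yl)-2,10-dimethyl-6-methylidene-13-oxotridec-9-enal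
Conditions: Dess–Martin periodinane, pyridine, CH2Cl2, 0 °C → rt
Reagents that add atoms: none
Why: Dess–Martin oxidation under buffered, non-enolising conditions converts the primary alcohol into the aldehyde without over-oxidation and should preserve the α-methyl stereocentre; the aldehyde is used at once.

Step 11
Reactants: 22 methyl glyoxylate (freshly cracked monomer); 23 diphenyl phosphite
Product: 24 methyl 2-(diphenoxyphosphoryl)-2-hydroxyacetate (racemic)
Conditions: CH2Cl2, 0 °C → rt, no base
Reagents that add atoms: none
Why: Pudovik reaction: the P–H bond of the acidic diaryl phosphite adds to the highly electrophilic glyoxylate aldehyde without added base, which avoids the base-induced phosphonate-to-phosphate (phospha-Brook) rearrangement of the α-hydroxy phosphonate.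

Step 12
Reactants: 24 methyl 2-(diphenoxyphosphoryl)-2-hydroxyacetate; 25 propanoyl chloride
Product: 26 methyl 2-(diphenoxyphosphoryl)-2-(propanoyloxy)acetate (racemic)
Conditions: pyridine, CH2Cl2, −10 → 0 °C
Reagents that add atoms: none
Why: O-Acylation of the secondary alcohol by the acid chloride with pyridine at low temperature is faster than any rearrangement of the hydroxy phosphonate and gives an α-acyloxy phosphonoacetate, a known class of olefination reagent.

Step 13
Reactants: 21 (2S,9E)-13-(furan-3-yl)-2,10-dimethyl-6-methylidene-13-oxotridec-9-enal; 26 methyl 2-(diphenoxyphosphoryl)-2-(propanoyloxy)acetate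
Product: 28 methyl (2E,4S,11E)-15-(furan-3-yl)-4,12-dimethyl-8-methylidene-15-oxo-2-(propanoyloxy)pentadeca-2,11-dienoate, via sodium salt of phosphonate 27 (not isolated)
Conditions: 26 (1.3 equiv), NaH (1.2 equiv), THF, 0 °C; then 21, −78 → −20 °C
Reagents that add atoms: none
Why: HWE olefination in its diaryl phosphonate form: the stabilised anion 27 adds to the aldehyde far faster than to the aryl ketone, and the electron-poor aryloxy groups make collapse of the first-formed adduct fast and irreversible, which for α-substituted diaryl phosphonoacetates places the aldehyde substituent cis to the ester and here should favour the (2E)-enol ester; the weakly basic anion at low temperature should spare the α-stereocentre, and the geometric isomers are separated by chromatography so that only the (2E)-isomer enters step 14.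

Step 14
Reactants: 28 methyl (2E,4S,11E)-15-(furan-3-yl)-4,12-dimethyl-8-methylidene-15-oxo-2-(propanoyloxy)pentadeca-2,11-dienoate
Product: 30 (5E)-5-[(2S,9E)-13-(furan-3-yl)-2,10-dimethyl-6-methylidene-13-oxotridec-9-en-1-ylidene]-4-hydroxy-3-methylfuran-2(5H)-one (target CNP0018618.1), via dilithium tetronate ketone enolate 29 (not isolated)
Conditions: LiN(SiMe3)2 (3.2 equiv), THF, −78 → −30 °C, 28 added to the base; then 1 M HCl, 0 °C, dim light
Reagents that add atoms: none
Why: Excess LiN(SiMe3)2 first converts the furyl ketone into its lithium enolate, which takes no further part, and then deprotonates the propanoate CH2, the only ester α-position in the molecule; this ester enolate attacks the methyl ester carbonyl held on the same enol carbon, methoxide leaves, and the C3–H of the new furan-2,4-dione is removed at once to give tetronate 29, which makes the closure irreversible. The closest known reaction type is the Dieckmann (Lacey–Dieckmann-type) cyclisation of 2-acyloxy esters and 2-acyloxyacrylates to tetronic acids and 5-ylidene tetronic acids. The ring O1–C2–C3–C4–C5 closes by C3–C4 bond formation in a 5-exo-trig mode at the ester carbonyl (formally 5-(enolendo)-exo-trig, a mode that this class of ester enolate closure is known to tolerate). No stereocentre is formed; the (S)-centre is only carried through. The step needs site selectivity for deprotonation at the propanoate over the allylic C–H of the stereocentre, which the far higher kinetic acidity of the unhindered ester CH2 compared with the tertiary γ-C–H should secure, and it needs retention of the (E)-geometry, which follows because the acyloxy donor and the ester acceptor sit on one and the same sp2 carbon, so that ring closure involves neither rotation about nor addition to the C=C bond. Low temperature and inverse addition are chosen to keep the ester enolate from fragmenting to methylketene before it cyclises, and the cold, mild acidification only protonates the tetronate and the ketone enolate.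

**Compound list**

1 | tert-butyl acetate | CC(=O)OC(C)(C)C | starting material
2 | 2,3-dibromopropene | C=C(Br)CBr | starting material
3 | lithium enolate of tert-butyl acetate | [Li+].C=C([O-])OC(C)(C)C | intermediate
4 | tert-butyl 4-bromopent-4-enoate | C=C(Br)CCC(=O)OC(C)(C)C | intermediate
5 | 4-bromopent-4-enal | C=C(Br)CCC=O | intermediate
6 | isopropenylmagnesium bromide (prop-1-en-2-ylmagnesium bromide) | CC(=C)[Mg]Br | starting material
7 | rac-6-bromo-2-methylhepta-1,6-dien-3-ol | C=C(C)C(O)CCC(Br)=C | intermediate
8 | ethyl 3-(furan-3-yl)-3-oxopropanoate | CCOC(=O)CC(=O)c1ccoc1 | starting material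
9 | rac-6-bromo-2-methylhepta-1,6-dien-3-yl 3-(furan-3-yl)-3-oxopropanoate | C=C(C)C(CCC(Br)=C)OC(=O)CC(=O)c1ccoc1 | intermediate
10 | rac-(4E)-8-bromo-2-(furan-3-carbonyl)-4-methylnona-4,8-dienoic acid | C=C(Br)CC/C=C(\C)CC(C(=O)O)C(=O)c1ccoc1 | intermediate
11 | (4E)-8-bromo-1-(furan-3-yl)-4-methylnona-4,8-dien-1-one | C=C(Br)CC/C=C(\C)CCC(=O)c1ccoc1 | intermediate
12 | (4R)-4-benzyl-3-propanoyl-1,3-oxazolidin-2-one | CCC(=O)N1[C@H](Cc2ccccc2)COC1=O | starting material
13 | allyl iodide (3-iodoprop-1-ene) | C=CCI | starting material
14 | sodium (Z)-enolate of 12 | [Na+].C/C=C(\[O-])N1[C@H](Cc2ccccc2)COC1=O | intermediate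
15 | (4R)-4-benzyl-3-[(2S)-2-methylpent-4-enoyl]-1,3-oxazolidin-2-one | C=CC[C@H](C)C(=O)N1[C@H](Cc2ccccc2)COC1=O | intermediate
16 | (2S)-2-methylpent-4-en-1-ol | C=CC[C@H](C)CO | intermediate
17 | tert-butyldimethyl{[(2S)-2-methylpent-4-en-1-yl]oxy}silane | C=CC[C@H](C)CO[Si](C)(C)C(C)(C)C | intermediate
18 | 9-[(4S)-5-{[tert-butyl(dimethyl)silyl]oxy}-4-methylpentyl]-9-borabicyclo[3.3.1]nonane | B1(CCC[C@H](C)CO[Si](C)(C)C(C)(C)C)C2CCCC1CCC2 | intermediate
19 | (4E,12S)-13-[(tert-butyldimethylsilyl)oxy]-1-(furan-3-yl)-4,12-dimethyl-8-methylidenetridec-4-en-1-one | C=C(CC/C=C(\C)CCC(=O)c1ccoc1)CCC[C@H](C)CO[Si](C)(C)C(C)(C)C | intermediate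
20 | (4E,12S)-1-(furan-3-yl)-13-hydroxy-4,12-dimethyl-8-methylidenetridec-4-en-1-one | C=C(CC/C=C(\C)CCC(=O)c1ccoc1)CCC[C@H](C)CO | intermediate
21 | (2S,9E)-13-(furan-3-yl)-2,10-dimethyl-6-methylidene-13-oxotridec-9-enal | C=C(CC/C=C(\C)CCC(=O)c1ccoc1)CCC[C@H](C)C=O | intermediate
22 | methyl glyoxylate | COC(=O)C=O | starting material
23 | diphenyl phosphite | O=[PH](Oc1ccccc1)Oc1ccccc1 | starting material
24 | methyl 2-(diphenoxyphosphoryl)-2-hydroxyacetate (racemic) | COC(=O)C(O)P(=O)(Oc1ccccc1)Oc1ccccc1 | intermediate
25 | propanoyl chloride | CCC(=O)Cl | starting material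
26 | methyl 2-(diphenoxyphosphoryl)-2-(propanoyloxy)acetate (racemic) | CCC(=O)OC(C(=O)OC)P(=O)(Oc1ccccc1)Oc1ccccc1 | intermediate
27 | sodium salt (carbanion) of 26 | [Na+].CCC(=O)O[C-](C(=O)OC)P(=O)(Oc1ccccc1)Oc1ccccc1 | intermediate
28 | methyl (2E,4S,11E)-15-(furan-3-yl)-4,12-dimethyl-8-methylidene-15-oxo-2-(propanoyloxy)pentadeca-2,11-dienoate | C=C(CC/C=C(\C)CCC(=O)c1ccoc1)CCC[C@H](C)/C=C(C(=O)OC)/OC(=O)CC | intermediate
29 | dilithium salt of 30 (tetronate and ketone enolate) | [Li+].[Li+].C=C(CC/C=C(\C)CC=C([O-])c1ccoc1)CCC[C@H](C)/C=C1/OC(=O)C(C)=C1[O-] | intermediate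
30 | (5E)-5-[(2S,9E)-13-(furan-3-yl)-2,10-dimethyl-6-methylidene-13-oxotridec-9-en-1-ylidene]-4-hydroxy-3-methylfuran-2(5H)-one | C=C(CC/C=C(\C)CCC(=O)c1ccoc1)CCC[C@H](C)/C=C1/OC(=O)C(C)=C1O | target

**Step count**

Total step count: 14. Longest linear sequence: 9 steps (steps 1, 2, 3, 4, 8, 9, 10, 13, 14).

**Steps most likely to fail**

Step 14. The propanoate enolate may fragment to methylketene with loss of the acyl group before it cyclises. Deprotonation may also occur at the allylic stereocentre, causing epimerisation or deconjugation, and the exocyclic double bond may isomerise during acidification. The fallback sets out from aldehyde 21 and comes back at 30; it brings the ring in preformed instead of closing it. Commercial 3-methyltetronic acid is O-methylated (Me2SO4, K2CO3, acetone) to 4-methoxy-3-methylfuran-2(5H)-one F1. Its C5 lithium derivative (LiN(iPr)2, THF, −78 °C) is added to 21, which should give the aldol adduct 5-[(2S,9E)-13-(furan-3-yl)-1-hydroxy-2,10-dimethyl-6-methylidene-13-oxotridec-9-en-1-yl]-4-methoxy-3-methylfuran-2(5H)-one F2 as a diastereomer mixture. Mesylation (MsCl, Et3N, CH2Cl2) gives the methanesulfonate F3, and elimination with DBU should give the 5-ylidene 4-O-methyl tetronates. The (5E)-5-ylidene 4-O-methyl tetronate F4 is separated by chromatography from its (5Z)-isomer F5, which is re-equilibrated by irradiation and recycled. O-Demethylation of F4 with lithium propanethiolate (LiSPr) in DMF then gives 30.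

Step 13. The olefination may show too little preference for the ester-cis geometry, and the α-methyl aldehyde may epimerise under the basic conditions. The fallback sets out from 21 and comes back at 30; the geometry is corrected after ring closure instead of being demanded from the olefination. The olefination is run for conversion only, and the ester-trans isomer methyl (2Z,4S,11E)-15-(furan-3-yl)-4,12-dimethyl-8-methylidene-15-oxo-2-(propanoyloxy)pentadeca-2,11-dienoate F6 is carried through the Dieckmann conditions of step 14. This should give the (5Z)-ylidene tetronic acid (5Z)-5-[(2S,9E)-13-(furan-3-yl)-2,10-dimethyl-6-methylidene-13-oxotridec-9-en-1-ylidene]-4-hydroxy-3-methylfuran-2(5H)-one F7. Irradiation of F7 (350 nm, degassed MeCN) should lead to a photostationary mixture of ylidene isomers, from which 30 is separated by chromatography while F7 is recycled.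

Step 4. Transesterification of the hindered secondary allylic alcohol may be incomplete; the allylic ester may eliminate thermally or the bromodiene may polymerise at the temperature needed for rearrangement, and the alkene geometry may erode. The fallback sets out from 7 and comes back at 11; it separates the sigmatropic step from the introduction of the furyl ketone. Johnson–Claisen rearrangement of 7 with triethyl orthoacetate (cat. propanoic acid, 140 °C) should give ethyl (4E)-8-bromo-4-methylnona-4,8-dienoate F8. Treatment with MeNH(OMe)·HCl and iPrMgCl (THF, −20 °C) converts it into the Weinreb amide (4E)-8-bromo-N-methoxy-N,4-dimethylnona-4,8-dienamide F9. Addition of 3-furyllithium (3-bromofuran, nBuLi, THF, −78 °C) then gives 11.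

**Further compounds**

F1 | step 14 | 4-methoxy-3-methylfuran-2(5H)-one | COC1=C(C)C(=O)OC1
F2 | step 14 | 5-[(2S,9E)-13-(furan-3-yl)-1-hydroxy-2,10-dimethyl-6-methylidene-13-oxotridec-9-en-1-yl]-4-methoxy-3-methylfuran-2(5H)-one (diastereomer mixture) | C=C(CC/C=C(\C)CCC(=O)c1ccoc1)CCC[C@H](C)C(O)C1OC(=O)C(C)=C1OC
F3 | step 14 | methanesulfonate of F2 | C=C(CC/C=C(\C)CCC(=O)c1ccoc1)CCC[C@H](C)C(OS(C)(=O)=O)C1OC(=O)C(C)=C1OC
F4 | step 14 | (5E)-5-[(2S,9E)-13-(furan-3-yl)-2,10-dimethyl-6-methylidene-13-oxotridec-9-en-1-ylidene]-4-methoxy-3-methylfuran-2(5H)-one | C=C(CC/C=C(\C)CCC(=O)c1ccoc1)CCC[C@H](C)/C=C1/OC(=O)C(C)=C1OC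
F5 | step 14 | (5Z)-5-[(2S,9E)-13-(furan-3-yl)-2,10-dimethyl-6-methylidene-13-oxotridec-9-en-1-ylidene]-4-methoxy-3-methylfuran-2(5H)-one | C=C(CC/C=C(\C)CCC(=O)c1ccoc1)CCC[C@H](C)/C=C1\OC(=O)C(C)=C1OC
F6 | step 13 | methyl (2Z,4S,11E)-15-(furan-3-yl)-4,12-dimethyl-8-methylidene-15-oxo-2-(propanoyloxy)pentadeca-2,11-dienoate | C=C(CC/C=C(\C)CCC(=O)c1ccoc1)CCC[C@H](C)/C=C(/C(=O)OC)OC(=O)CC
F7 | step 13 | (5Z)-5-[(2S,9E)-13-(furan-3-yl)-2,10-dimethyl-6-methylidene-13-oxotridec-9-en-1-ylidene]-4-hydroxy-3-methylfuran-2(5H)-one | C=C(CC/C=C(\C)CCC(=O)c1ccoc1)CCC[C@H](C)/C=C1\OC(=O)C(C)=C1O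
F8 | step 4 | ethyl (4E)-8-bromo-4-methylnona-4,8-dienoate | C=C(Br)CC/C=C(\C)CCC(=O)OCC
F9 | step 4 | (4E)-8-bromo-N-methoxy-N,4-dimethylnona-4,8-dienamide | C=C(Br)CC/C=C(\C)CCC(=O)N(C)OC
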